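**Retrosynthetic overview**
1. Target 30 ⇐ O-demethylation, C3 desilylation and alcohol oxidation of carbinol 27 ⇐ intermolecular aldol addition of the C1 bridgehead carbanion of vinylogous ester 24 to 2-methylpropanal.
2. Key step: bicyclic trione 21 ⇐ intermolecular Claisen-type C-acylation of cyclohexanone enol ether 18 with malonyl dichloride (three-carbon fragment), closed by a second acylation (Effenberger annulation; C1–C2, then C4–C5).
3. Ketone 16 ⇐ α-prenylation (C5) ⇐ copper-catalysed 1,4-addition of homoprenyl Grignard to 3-methyl enone 9 (C8 quaternary centre, anti to the C7 prenyl) ⇐ methyl 1,4-addition/Saegusa oxidation of enone 7.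
4. (R)-Enone 7 ⇐ aldol condensation of keto aldehyde 6 ⇐ organocatalytic intermolecular Michael addition of 5-methylhex-4-enal to but-3-en-2-one (sets C7, the only reagent-controlled stereocentre); aldehyde from a Johnson–Claisen rearrangement.
5. Ring order: carbocycle C9–C1–C8–C7–C6–C5 first (step 4), then the oxygenated ring C1–C2–C3–C4–C5–C9 (step 10).

Assumption: the target is the enol tautomer as drawn; bicyclic compounds are named with acylphloroglucinol numbering (C1 acyl bridgehead, C2–C4 oxygenated bridge, C5 prenyl bridgehead, C6 CH2, C7 CH, C8 quaternary carbon, C9 bridging C=O), monocycles with their own ring numbering; prenyl = 3-methylbut-2-en-1-yl, homoprenyl = 4-methylpent-3-en-1-yl.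

The route is a proposal based on known reaction types and has not been run; the CIP descriptors in the names were assigned by hand.

**Step 1**
Reactants: 1 2-methylbut-3-en-2-ol; 2 triethyl orthoacetate
Product: 3 ethyl 5-methylhex-4-enoate
Conditions: EtCO2H (cat.), 140 °C, EtOH distilled off
Reagents that add atoms: none
Why: Johnson–Claisen rearrangement, in which the mixed ketene acetal formed by acid-catalysed exchange undergoes a [3,3]-sigmatropic shift that turns the tertiary allylic alcohol into the trisubstituted alkene and places the ester two carbons away; no stereocentre is formed.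

**Step 2**
Reactants: 3 ethyl 5-methylhex-4-enoate
Product: 4 5-methylhex-4-enal
Conditions: i-Bu2AlH (1.05 equiv), CH2Cl2, −78 °C; then 1 M HCl
Reagents that add atoms: none
Why: Partial ester reduction with i-Bu2AlH stops at the tetrahedral aluminium hemiacetal at −78 °C and releases the aldehyde only on work-up, the trisubstituted alkene being inert.

**Step 3**
Reactants: 4 5-methylhex-4-enal; 5 but-3-en-2-one
Product: 6 (2R)-2-prenyl-5-oxohexanal
Conditions: (R)-2-[methoxy(diphenyl)methyl]pyrrolidine (5 mol %), ethyl 3,4-dihydroxybenzoate (20 mol %), neat, 4 °C, 36 h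
Reagents that add atoms: none
Why: Enamine-catalysed intermolecular Michael addition, in which the (E)-enamine of 4 is shielded on one face by the C(Ph)2OMe group of the (R)-catalyst so that the hydrogen-bond-activated enone adds to the open face and gives the (R) stereocentre (future C7), from which all other centres are relayed.

**Step 4**
Reactants: 6 (2R)-2-prenyl-5-oxohexanal
Product: 7 (4R)-4-prenylcyclohex-2-en-1-one
Conditions: LiOH (20 mol %), i-PrOH, 25 °C
Reagents that add atoms: none
Why: Intramolecular aldol condensation, in which the methyl ketone enolate closes onto the aldehyde and the aldol dehydrates to the conjugated enone under mild conditions where ring closure outruns enolisation of the α-branched aldehyde, so the stereocentre is kept.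

**Step 5**
Reactants: 7 (4R)-4-prenylcyclohex-2-en-1-one
Product: 8 (3R,4R)-3-methyl-4-prenyl-1-(trimethylsilyloxy)cyclohex-1-ene
Conditions: MeMgBr, CuBr·SMe2 (10 mol %), TMSCl, DMPU, THF, −78 °C; Et3N quench
Reagents that add atoms: methylmagnesium bromide, C[Mg]Br; chlorotrimethylsilane, C[Si](C)(C)Cl
Why: Copper-catalysed, TMSCl-accelerated conjugate addition of the Grignard reagent occurs anti to the C4 prenyl group and the enolate is trapped regiospecifically as the silyl enol ether; the new methyl-bearing centre is transient because it is planarised in step 6.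

**Step 6**
Reactants: 8 (3R,4R)-3-methyl-4-prenyl-1-(trimethylsilyloxy)cyclohex-1-ene
Product: 9 (4R)-3-methyl-4-prenylcyclohex-2-en-1-one
Conditions: Pd(OAc)2 (10 mol %), O2 (1 atm), DMSO, 25 °C
Reagents that add atoms: none
Why: Saegusa–Ito oxidation, in which the palladium enolate has its only β-hydrogen at C3, so β-hydride elimination regenerates the enone with the methyl on the β-carbon while C4 is untouched and O2 returns zerovalent palladium to divalent palladium.

**Step 7**
Reactants: 9 (4R)-3-methyl-4-prenylcyclohex-2-en-1-one; 10 5-bromo-2-methylpent-2-ene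
Product: 13 (3S,4R)-3-homoprenyl-3-methyl-4-prenylcyclohexan-1-one, via Grignard reagent 11 (not isolated), via silyl enol ether 12 (not isolated)
Conditions: 10, Mg, THF, 25 °C; then 9, CuBr·SMe2 (20 mol %), TMSCl, DMPU, THF, −78 → −30 °C; then 1 M HCl, 0 °C
Reagents that add atoms: none
Why: Copper-catalysed conjugate addition to the β,β-disubstituted enone (activated by TMSCl/DMPU) proceeds by axial attack anti to the C4 prenyl group, which allylic strain against the 3-methyl holds pseudoaxial, so the quaternary centre (future C8) forms with homoprenyl trans and methyl cis to prenyl, and acidic work-up unmasks the ketone.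

**Step 8**
Reactants: 13 (3S,4R)-3-homoprenyl-3-methyl-4-prenylcyclohexan-1-one; 14 1-bromo-3-methylbut-2-ene
Product: 16 (2R,4S,5S)-5-homoprenyl-5-methyl-2,4-diprenylcyclohexan-1-one, via lithium enolate 15 (not isolated)
Conditions: LiN(i-Pr)2, THF, −78 °C; then 14, DMPU, −78 → −20 °C
Reagents that add atoms: none
Why: Kinetic deprotonation takes the unhindered CH2 remote from the quaternary carbon and the enolate is alkylated by the allylic bromide (SN2 enolate alkylation); the new centre (future C5) is drawn as the equatorial epimer, but its configuration is irrelevant because it is planarised in step 10.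

**Step 9**
Reactants: 16 (2R,4S,5S)-5-homoprenyl-5-methyl-2,4-diprenylcyclohexan-1-one
Product: 18 (3R,4S,6R)-3-homoprenyl-1-methoxy-3-methyl-4,6-diprenylcyclohex-1-ene, via dimethyl ketal 17 (not isolated)
Conditions: HC(OMe)3, p-TsOH·H2O (2 mol %), MeOH, 25 °C; then TMSOTf, i-Pr2NEt, CH2Cl2, −20 → 25 °C
Reagents that add atoms: trimethyl orthoformate, COC(OC)OC
Why: Acid-catalysed ketalisation followed by Gassman-type TMSOTf/amine elimination of methanol gives the methyl enol ether (expected mainly as the less substituted isomer) under buffered, low-temperature conditions that spare the three trisubstituted alkenes, and any Δ(1,6) isomer converges in step 10.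

**Step 10**
Reactants: 18 (3R,4S,6R)-3-homoprenyl-1-methoxy-3-methyl-4,6-diprenylcyclohex-1-ene; 19 malonyl dichloride
Product: 21 (1S,5R,7S,8R)-8-homoprenyl-8-methyl-5,7-diprenylbicyclo[3.3.1]nonane-2,4,9-trione, via acyl chloride 20 (not isolated)
Conditions: 19 (2 equiv), Et2O, −20 → 25 °C, 24 h; then KOH, BnEt3NCl (10 mol %), H2O, 25 °C; then HCl to pH 2
Reagents that add atoms: water, O
Why: Effenberger annulation, i.e. an intermolecular Claisen-type C-acylation of the enol ether at C1 (anti to the axial C8 methyl) followed, once loss of HCl has re-formed the enol ether toward C5, by intramolecular C-acylation at C5; the three-carbon bridge can only span C1 and C5 diaxially on the face opposite the equatorial C7 prenyl, which fixes both bridgeheads, and aqueous KOH hydrolyses the chloro ether and enol lactone by-products to the trione. Yields of this annulation are typically modest.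

**Step 11**
Reactants: 21 (1S,5R,7S,8R)-8-homoprenyl-8-methyl-5,7-diprenylbicyclo[3.3.1]nonane-2,4,9-trione
Product: 22 (1S,5R,7S,8R)-8-homoprenyl-4-methoxy-8-methyl-5,7-diprenylbicyclo[3.3.1]non-3-ene-2,9-dione
Conditions: HC(OMe)3, p-TsOH·H2O (5 mol %), MeOH, 50 °C; chromatography, 2-methoxy isomer resubmitted
Reagents that add atoms: trimethyl orthoformate, COC(OC)OC
Why: Acid-catalysed enol etherification of the β-diketone under equilibrating conditions gives both vinylogous methyl esters (no selectivity is expected), of which the 4-methoxy isomer (C2 ketone next to the bridgehead C1–H, as needed for step 13) is separated and the 2-methoxy isomer is re-equilibrated; no stereocentre changes.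

**Step 12**
Reactants: 22 (1S,5R,7S,8R)-8-homoprenyl-4-methoxy-8-methyl-5,7-diprenylbicyclo[3.3.1]non-3-ene-2,9-dione
Product: 24 (1R,5R,7S,8R)-8-homoprenyl-4-methoxy-8-methyl-5,7-diprenyl-3-(trimethylsilyl)bicyclo[3.3.1]non-3-ene-2,9-dione, via vinyllithium 23 (not isolated)
Conditions: lithium 2,2,6,6-tetramethylpiperidide, TMSCl (in situ), THF, −78 °C
Reagents that add atoms: chlorotrimethylsilane, C[Si](C)(C)Cl
Why: The vinylic C3–H between the ketone and the enol ether carbon is the kinetically most accessible acidic site, so the hindered amide base with in situ silyl chloride quench gives the C3 silane (vinylic lithiation–silylation), which blocks this position for step 13.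

**Step 13**
Reactants: 24 (1R,5R,7S,8R)-8-homoprenyl-4-methoxy-8-methyl-5,7-diprenyl-3-(trimethylsilyl)bicyclo[3.3.1]non-3-ene-2,9-dione; 25 2-methylpropanal
Product: 27 (1S,5R,7S,8R)-8-homoprenyl-1-(1-hydroxy-2-methylpropyl)-4-methoxy-8-methyl-5,7-diprenyl-3-(trimethylsilyl)bicyclo[3.3.1]non-3-ene-2,9-dione, via bridgehead lithium species 26 (not isolated)
Conditions: LiN(i-Pr)2, THF, −78 → −40 °C; then 25, −78 °C; then AcOH, −78 °C
Reagents that add atoms: none
Why: With C3 blocked the amide base removes the bridgehead C1–H, acidified by the flanking C2 and C9 carbonyls, and the geometrically fixed bridgehead carbanion adds to the aldehyde in an intermolecular aldol addition, creating the congested C1 quaternary centre with the only configuration the bicycle allows (both carbinol epimers are carried on).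

**Step 14**
Reactants: 27 (1S,5R,7S,8R)-8-homoprenyl-1-(1-hydroxy-2-methylpropyl)-4-methoxy-8-methyl-5,7-diprenyl-3-(trimethylsilyl)bicyclo[3.3.1]non-3-ene-2,9-dione
Product: 28 (1S,5R,7S,8R)-8-homoprenyl-4-methoxy-8-methyl-1-(2-methylpropanoyl)-5,7-diprenyl-3-(trimethylsilyl)bicyclo[3.3.1]non-3-ene-2,9-dione
Conditions: Dess–Martin periodinane, CH2Cl2, 25 °C
Reagents that add atoms: none
Why: Dess–Martin oxidation converts the hindered secondary alcohol into the ketone under neutral, non-enolising conditions that leave the vinylsilane, the enol ether and the alkenes intact, and it removes the carbinol stereocentre.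

**Step 15**
Reactants: 28 (1S,5R,7S,8R)-8-homoprenyl-4-methoxy-8-methyl-1-(2-methylpropanoyl)-5,7-diprenyl-3-(trimethylsilyl)bicyclo[3.3.1]non-3-ene-2,9-dione
Product: 29 (1R,5R,7S,8R)-8-homoprenyl-4-methoxy-8-methyl-1-(2-methylpropanoyl)-5,7-diprenylbicyclo[3.3.1]non-3-ene-2,9-dione
Conditions: n-Bu4NF, AcOH, THF, 0 °C
Reagents that add atoms: none
Why: Protodesilylation, in which fluoride attacks silicon and the C3 carbanion of the vinylogous ester is protonated by the acetic acid buffer, the buffer preventing retro-Claisen cleavage of the bridgehead triketone.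

**Step 16**
Reactants: 29 (1R,5R,7S,8R)-8-homoprenyl-4-methoxy-8-methyl-1-(2-methylpropanoyl)-5,7-diprenylbicyclo[3.3.1]non-3-ene-2,9-dione
Product: 30 (1R,5R,7S,8R)-4-hydroxy-8-homoprenyl-8-methyl-1-(2-methylpropanoyl)-5,7-diprenylbicyclo[3.3.1]non-3-ene-2,9-dione
Conditions: LiCl, DMSO, 120 °C, argon; then 1 M HCl
Reagents that add atoms: none
Why: Krapcho-type dealkylation, in which chloride cleaves the O–CH3 bond of the vinylogous ester by SN2 attack at methyl and releases the diketonate without a hydroxide nucleophile that could cause retro-Claisen loss of the acyl group; acidification gives the enol and no stereocentre is touched.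

**Compound list**
1 | 2-methylbut-3-en-2-ol | CC(C)(O)C=C | starting material
2 | triethyl orthoacetate (1,1,1-triethoxyethane) | CC(OCC)(OCC)OCC | starting material
3 | ethyl 5-methylhex-4-enoate | CCOC(=O)CCC=C(C)C | intermediate
4 | 5-methylhex-4-enal | CC(C)=CCCC=O | intermediate
5 | but-3-en-2-one | CC(=O)C=C | starting material
6 | (2R)-2-(3-methylbut-2-en-1-yl)-5-oxohexanal | O=C[C@@H](CC=C(C)C)CCC(C)=O | intermediate
7 | (4R)-4-(3-methylbut-2-en-1-yl)cyclohex-2-en-1-one | O=C1C=C[C@@H](CC=C(C)C)CC1 | intermediate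
8 | trimethyl{[(3R,4R)-3-methyl-4-(3-methylbut-2-en-1-yl)cyclohex-1-en-1-yl]oxy}silane | C[Si](C)(C)OC1=C[C@H](C)[C@@H](CC=C(C)C)CC1 | intermediate
9 | (4R)-3-methyl-4-(3-methylbut-2-en-1-yl)cyclohex-2-en-1-one | O=C1C=C(C)[C@@H](CC=C(C)C)CC1 | intermediate
10 | 5-bromo-2-methylpent-2-ene | CC(C)=CCCBr | starting material
11 | (4-methylpent-3-en-1-yl)magnesium bromide | CC(C)=CCC[Mg]Br | intermediate
12 | trimethyl{[(3R,4R)-3-methyl-4-(3-methylbut-2-en-1-yl)-3-(4-methylpent-3-en-1-yl)cyclohex-1-en-1-yl]oxy}silane | CC(C)=CCC[C@]1(C)[C@@H](CC=C(C)C)CCC(O[Si](C)(C)C)=C1 | intermediate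
13 | (3S,4R)-3-methyl-4-(3-methylbut-2-en-1-yl)-3-(4-methylpent-3-en-1-yl)cyclohexan-1-one | CC(C)=CCC[C@]1(C)[C@@H](CC=C(C)C)CCC(=O)C1 | intermediate
14 | 1-bromo-3-methylbut-2-ene | CC(C)=CCBr | starting material
15 | lithium (4S,5S)-5-methyl-4-(3-methylbut-2-en-1-yl)-5-(4-methylpent-3-en-1-yl)cyclohex-1-en-1-olate | CC(C)=CCC[C@]1(C)[C@@H](CC=C(C)C)CC=C(O[Li])C1 | intermediate
16 | (2R,4S,5S)-5-methyl-2,4-bis(3-methylbut-2-en-1-yl)-5-(4-methylpent-3-en-1-yl)cyclohexan-1-one (equatorial C2 epimer drawn) | CC(C)=CCC[C@]1(C)[C@@H](CC=C(C)C)C[C@@H](CC=C(C)C)C(=O)C1 | intermediate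
17 | (2R,4S,5S)-1,1-dimethoxy-5-methyl-2,4-bis(3-methylbut-2-en-1-yl)-5-(4-methylpent-3-en-1-yl)cyclohexane | CC(C)=CCC[C@]1(C)[C@@H](CC=C(C)C)C[C@@H](CC=C(C)C)C(OC)(OC)C1 | intermediate
18 | (3R,4S,6R)-1-methoxy-3-methyl-4,6-bis(3-methylbut-2-en-1-yl)-3-(4-methylpent-3-en-1-yl)cyclohex-1-ene (major double-bond isomer) | CC(C)=CCC[C@]1(C)[C@@H](CC=C(C)C)C[C@@H](CC=C(C)C)C(OC)=C1 | intermediate
19 | malonyl dichloride (propanedioyl dichloride) | O=C(Cl)CC(Cl)=O | starting material
20 | 3-[(1R,5S,6R)-2-methoxy-6-methyl-3,5-bis(3-methylbut-2-en-1-yl)-6-(4-methylpent-3-en-1-yl)cyclohex-2-en-1-yl]-3-oxopropanoyl chloride | CC(C)=CCC[C@]1(C)[C@@H](CC=C(C)C)CC(CC=C(C)C)=C(OC)[C@@H]1C(=O)CC(Cl)=O | intermediate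
21 | (1S,5R,7S,8R)-8-methyl-5,7-bis(3-methylbut-2-en-1-yl)-8-(4-methylpent-3-en-1-yl)bicyclo[3.3.1]nonane-2,4,9-trione | CC(C)=CCC[C@]1(C)[C@@H](CC=C(C)C)C[C@@]2(CC=C(C)C)C(=O)[C@@H]1C(=O)CC2=O | intermediate
22 | (1S,5R,7S,8R)-4-methoxy-8-methyl-5,7-bis(3-methylbut-2-en-1-yl)-8-(4-methylpent-3-en-1-yl)bicyclo[3.3.1]non-3-ene-2,9-dione | CC(C)=CCC[C@]1(C)[C@@H](CC=C(C)C)C[C@@]2(CC=C(C)C)C(=O)[C@@H]1C(=O)C=C2OC | intermediate
23 | [(1S,5R,7S,8R)-4-methoxy-8-methyl-5,7-bis(3-methylbut-2-en-1-yl)-8-(4-methylpent-3-en-1-yl)-2,9-dioxobicyclo[3.3.1]non-3-en-3-yl]lithium | CC(C)=CCC[C@]1(C)[C@@H](CC=C(C)C)C[C@@]2(CC=C(C)C)C(=O)[C@@H]1C(=O)C([Li])=C2OC | intermediate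
24 | (1R,5R,7S,8R)-4-methoxy-8-methyl-5,7-bis(3-methylbut-2-en-1-yl)-8-(4-methylpent-3-en-1-yl)-3-(trimethylsilyl)bicyclo[3.3.1]non-3-ene-2,9-dione | CC(C)=CCC[C@]1(C)[C@@H](CC=C(C)C)C[C@@]2(CC=C(C)C)C(=O)[C@@H]1C(=O)C([Si](C)(C)C)=C2OC | intermediate
25 | 2-methylpropanal | CC(C)C=O | starting material
26 | [(1R,5R,7S,8R)-4-methoxy-8-methyl-5,7-bis(3-methylbut-2-en-1-yl)-8-(4-methylpent-3-en-1-yl)-2,9-dioxo-3-(trimethylsilyl)bicyclo[3.3.1]non-3-en-1-yl]lithium | CC(C)=CCC[C@]1(C)[C@@H](CC=C(C)C)C[C@@]2(CC=C(C)C)C(=O)[C@]1([Li])C(=O)C([Si](C)(C)C)=C2OC | intermediate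
27 | (1S,5R,7S,8R)-1-[(1RS)-1-hydroxy-2-methylpropyl]-4-methoxy-8-methyl-5,7-bis(3-methylbut-2-en-1-yl)-8-(4-methylpent-3-en-1-yl)-3-(trimethylsilyl)bicyclo[3.3.1]non-3-ene-2,9-dione | CC(C)=CCC[C@]1(C)[C@@H](CC=C(C)C)C[C@@]2(CC=C(C)C)C(=O)[C@]1(C(O)C(C)C)C(=O)C([Si](C)(C)C)=C2OC | intermediate
28 | (1S,5R,7S,8R)-4-methoxy-8-methyl-1-(2-methylpropanoyl)-5,7-bis(3-methylbut-2-en-1-yl)-8-(4-methylpent-3-en-1-yl)-3-(trimethylsilyl)bicyclo[3.3.1]non-3-ene-2,9-dione | CC(C)=CCC[C@]1(C)[C@@H](CC=C(C)C)C[C@@]2(CC=C(C)C)C(=O)[C@]1(C(=O)C(C)C)C(=O)C([Si](C)(C)C)=C2OC | intermediate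
29 | (1R,5R,7S,8R)-4-methoxy-8-methyl-1-(2-methylpropanoyl)-5,7-bis(3-methylbut-2-en-1-yl)-8-(4-methylpent-3-en-1-yl)bicyclo[3.3.1]non-3-ene-2,9-dione | CC(C)=CCC[C@]1(C)[C@@H](CC=C(C)C)C[C@@]2(CC=C(C)C)C(=O)[C@]1(C(=O)C(C)C)C(=O)C=C2OC | intermediate
30 | (1R,5R,7S,8R)-4-hydroxy-8-methyl-1-(2-methylpropanoyl)-5,7-bis(3-methylbut-2-en-1-yl)-8-(4-methylpent-3-en-1-yl)bicyclo[3.3.1]non-3-ene-2,9-dione | CC(C)=CCC[C@]1(C)[C@@H](CC=C(C)C)C[C@@]2(CC=C(C)C)C(=O)[C@]1(C(=O)C(C)C)C(=O)C=C2O | target

**Step count**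
Total steps: 16. Longest linear sequence: 16 steps (1 → 30; the Grignard reagent 11 is made and used within step 7).

**Steps most likely to fail, with fallbacks**

Step 10 (annulation with malonyl dichloride). It gives modest yields, forms a bond next to the quaternary C8 and competes with O-acylation. Fallback, setting out from ketone 16 and coming back at trione 21: build the oxygenated ring stepwise. Thermodynamic silylation of 16 (TMSCl, NaI, Et3N, MeCN) gives the tetrasubstituted trimethylsilyl enol ether F1. Mukaiyama aldol addition of F1 to 3-(trimethylsilyl)propynal (BF3·OEt2, CH2Cl2, −78 °C) forms the C5 quaternary centre on the face anti to the C7 prenyl group and gives the propargylic alcohol F2. Dess–Martin oxidation gives the silyl ynone F3, and n-Bu4NF/AcOH removes the alkynyl silane to give the terminal ynone F4. Cs2CO3 in MeCN then closes the C1–C2 bond by 6-endo-dig intramolecular Michael addition of the C1 enolate, giving the bicyclic enedione F5. Nucleophilic epoxidation (t-BuOOH, DBU, CH2Cl2; only the electron-poor alkene reacts) gives the epoxy ketone F6. Pd(PPh3)4 (zerovalent palladium) with 1,2-bis(diphenylphosphino)ethane in toluene at 80 °C isomerises F6 to the β-diketone, which is trione 21.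

Step 11 (regiochemistry of enol ether formation). The two vinylogous esters are expected in similar amounts and may be hard to separate. Fallback, setting out from trione 21 and coming back at carbinol 27: do not separate, and let the bridgehead chemistry sort the isomers. The crude mixture of 22 and the 2-methoxy regioisomer F7 is silylated as in step 12, giving 24 together with the silylated regioisomer F8. The mixture is then submitted to step 13. Only 24 has a bridgehead hydrogen flanked by two carbonyl groups, so only it should be converted into the much more polar carbinol 27. Unreacted F8 is recovered, desilylated (n-Bu4NF, AcOH) back to F7 and re-equilibrated under the step 11 conditions.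

Step 13 (bridgehead aldol). The hindered bridgehead lithium species may deprotonate the enolisable aldehyde or react incompletely. Fallback, setting out from 24 and coming back at carbinol 27: change the nucleophile. Lithiate 24 as in step 13 and quench with iodine (I2) to give the bridgehead iodide F9. Iodine–magnesium exchange with i-PrMgCl (THF, −78 °C) then gives the bridgehead magnesium chloride F10, a less basic and more oxophilic nucleophile, which adds to 2-methylpropanal 25 to give 27.

**Further compounds**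
F1 | step 10 | trimethyl{[(4S,5S)-5-methyl-2,4-bis(3-methylbut-2-en-1-yl)-5-(4-methylpent-3-en-1-yl)cyclohex-1-en-1-yl]oxy}silane | CC(C)=CCC[C@]1(C)[C@@H](CC=C(C)C)CC(CC=C(C)C)=C(O[Si](C)(C)C)C1
F2 | step 10 | (2R,4S,5S)-2-[(1RS)-1-hydroxy-3-(trimethylsilyl)prop-2-yn-1-yl]-5-methyl-2,4-bis(3-methylbut-2-en-1-yl)-5-(4-methylpent-3-en-1-yl)cyclohexan-1-one | CC(C)=CCC[C@]1(C)[C@@H](CC=C(C)C)C[C@](CC=C(C)C)(C(O)C#C[Si](C)(C)C)C(=O)C1
F3 | step 10 | (2S,4S,5S)-5-methyl-2,4-bis(3-methylbut-2-en-1-yl)-5-(4-methylpent-3-en-1-yl)-2-[3-(trimethylsilyl)prop-2-ynoyl]cyclohexan-1-one | CC(C)=CCC[C@]1(C)[C@@H](CC=C(C)C)C[C@](CC=C(C)C)(C(=O)C#C[Si](C)(C)C)C(=O)C1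
F4 | step 10 | (2S,4S,5S)-5-methyl-2,4-bis(3-methylbut-2-en-1-yl)-5-(4-methylpent-3-en-1-yl)-2-(prop-2-ynoyl)cyclohexan-1-one | CC(C)=CCC[C@]1(C)[C@@H](CC=C(C)C)C[C@](CC=C(C)C)(C(=O)C#C)C(=O)C1
F5 | step 10 | (1R,5R,7S,8R)-8-methyl-5,7-bis(3-methylbut-2-en-1-yl)-8-(4-methylpent-3-en-1-yl)bicyclo[3.3.1]non-2-ene-4,9-dione | CC(C)=CCC[C@]1(C)[C@@H](CC=C(C)C)C[C@@]2(CC=C(C)C)C(=O)[C@@H]1C=CC2=O
F6 | step 10 | 2,3-epoxide of F5 (oxirane on the exo face, C2/C3 configuration not specified; other centres as in F5) | CC(C)=CCC[C@]1(C)[C@@H](CC=C(C)C)C[C@@]2(CC=C(C)C)C(=O)[C@@H]1C3OC3C2=O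
F7 | step 11 | (1S,5R,7S,8R)-2-methoxy-8-methyl-5,7-bis(3-methylbut-2-en-1-yl)-8-(4-methylpent-3-en-1-yl)bicyclo[3.3.1]non-2-ene-4,9-dione | CC(C)=CCC[C@]1(C)[C@@H](CC=C(C)C)C[C@@]2(CC=C(C)C)C(=O)[C@@H]1C(OC)=CC2=O
F8 | step 11 | (1S,5S,7S,8R)-2-methoxy-8-methyl-5,7-bis(3-methylbut-2-en-1-yl)-8-(4-methylpent-3-en-1-yl)-3-(trimethylsilyl)bicyclo[3.3.1]non-2-ene-4,9-dione | CC(C)=CCC[C@]1(C)[C@@H](CC=C(C)C)C[C@@]2(CC=C(C)C)C(=O)[C@@H]1C(OC)=C([Si](C)(C)C)C2=O
F9 | step 13 | (1S,5R,7S,8R)-1-iodo-4-methoxy-8-methyl-5,7-bis(3-methylbut-2-en-1-yl)-8-(4-methylpent-3-en-1-yl)-3-(trimethylsilyl)bicyclo[3.3.1]non-3-ene-2,9-dione | CC(C)=CCC[C@]1(C)[C@@H](CC=C(C)C)C[C@@]2(CC=C(C)C)C(=O)[C@]1(I)C(=O)C([Si](C)(C)C)=C2OC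
F10 | step 13 | chlorido[(1S,5R,7S,8R)-4-methoxy-8-methyl-5,7-bis(3-methylbut-2-en-1-yl)-8-(4-methylpent-3-en-1-yl)-2,9-dioxo-3-(trimethylsilyl)bicyclo[3.3.1]non-3-en-1-yl]magnesium | CC(C)=CCC[C@]1(C)[C@@H](CC=C(C)C)C[C@@]2(CC=C(C)C)C(=O)[C@]1([Mg]Cl)C(=O)C([Si](C)(C)C)=C2OC
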